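Every first end group charged stays in the closed flask, so free first end groups, links and anything unseen always add up to the charge. We are asked about the north-east flask, which is the one followed so far.

| flask | first end groups | second end groups | temperature | remark | time |
|---|---|---|---|---|---|
| north-east | 0.10 M | 0.090 M | 25 °C | the very flask that is asked about, followed so far |  |
| south-west | 0.10 M | 0.060 M | 10 °C | run made earlier |  |
| flask | 0.10 M | 0.0900 M | 25 °C |  | 25 h |

- north-east (time / h: links / %, first end groups / %): 1.33: 56.2, 9.5; 4.00: 55.7, 9.6; 8.00: 56.6, 11.1; 10.0: 57.1, 10.1; 15.0: 56.1, 10.7
- south-west (time / h: links / %, first end groups / %): 0.333: 44.4, 39.7; 0.833: 45.2, 40.3; 2.00: 44.4, 39.5; 3.00: 45.9, 39.1; 4.00: 45.3, 40.3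

(scatter of a reading: 0.5 percentage points)

- what is added takes up no volume worth counting
- the numbers in the tables scatter by 0.5 percentage points (one standard deviation)
- a reading or a percentage of links counts all its forms, free or not

- green: at 25 h add second end groups, 50.0% of the amount charged, then wait 2.0 d
- red: at 25 h raise the temperature by 25 K, then wait 2.0 d
- blue: at 25 h add first end groups, 50.0% of the amount charged, then wait 2.0 d
- teal: change nothing and wait 2.0 d more

* links, in percent of the first end groups first charged, at 25 h
* what to do for the largest gain in links; "none" if nothing gains more than 2 percentage points (green / red / blue / teal / none)
* links present, in percent of the first end groups first charged, after red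
* links present, in percent of the first end groups first charged, after teal

We read the north-east table down its columns. Links go from 56.2% at 1.33 h to 56.1% at 15.0 h, which is flat within the scatter, and their mean is 56.3%. Free first end groups average 10.2%, close to the excess of 10.0% in the charge. So 89.8% of the first end groups were consumed, which matches the second charge within the scatter, and second end groups are the limiting reagent.

Now we set the columns against each other. Links fall short of what was consumed, so an unseen product exists. Their quotient, 62.7%, we call the link share, the links formed per first end group consumed. The south-west table gives 74.8%, higher, but that run differs in both temperature and second charge, so we carry the share over with both held.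

Our reckoning for 25 h is therefore 56.3%, and the same after teal. Added first end groups find no second end groups to react with. Added second end groups, 0.0450 M, exceed the free first end groups, so green should gain the share of those free groups, 6.4 percentage points, which is above the margin. Neither run shows links changing once flat, so we also keep 56.3% after red, though neither run was warmed.

The forecast gives 56.3%, green, 56.3% after teal and, unlike us, 37.5% after red, reasoning “If links and the hidden form equilibrate”.

The flask gives 56.4%, green with a gain of 6.5 points, 56.4% after red and 56.4% after teal.

    first end groups + second end groups → links (k = 0.270 M⁻¹ s⁻¹, Ea = 35.0 kJ mol⁻¹)
    first end groups + second end groups → rings, rate k2*[first end groups] as long as [second end groups] is above zero (k = 0.00460 s⁻¹, Ea = 95.0 kJ mol⁻¹)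
    crystals ⇌ links, rate k3*(cs3 - [links]) while solid is left; crystals form when [links] > cs3 (solubility = 0.0550 M, k = 0.00550 s⁻¹)
    second end groups + links ⇌ idle adduct, settled at all times (K = 4.70 M⁻¹, ΔH = −55.0 kJ mol⁻¹)
    (constants at 25 °C)

The unseen product is rings, 33.6% at 25.0 h, and the conversion into rings is the main reason why this flask holds 56.4% links and not the 90.0% of the run without that step. Green gains 6.5 points against our 6.4 points, which is 65.0% of the 10.0% free first end groups at 25.0 h and not our link share of 62.7%, so the closeness of those two gains does not show the link share holding for what green adds. On the neighbour charged with 0.17 M of first end groups, at the same second charge and temperature, the link share gives 33.2% of its first charge, and that neighbour holds 33.2% links.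

The data are simulated for substances that don't exist; noise was put on by code.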